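Readings and results are calculated on assumed constants.

| flask | starting material | reagent | free catalyst | remark | time |
|---|---|---|---|---|---|
| noon | 0.0044 M | 0.0176 M | 16 µM | run made earlier |  |
| winter | 0.018 M | 0.0176 M | 16 µM | run made earlier |  |
| dusk | 0.016 M | 0.0176 M | 13 µM | run made earlier |  |
| zeta | 0.030 M | 0.0176 M | 10 µM |  | 30 min |
| gamma | 0.025 M | 0.0500 M | 5.0 µM |  | 30 min |
| beta | 0.0080 M | 0.0800 M | 10 µM |  | 30 min |
| delta | 0.0050 M | 0.0176 M | 16 µM |  | 30 min |
| eta | 0.0050 M | 0.0800 M | 50 µM |  | 30 min |
| alpha | 0.016 M | 0.0176 M | 16 µM |  | 30 min |

- noon (time / min: target / %, starting material / %): 2.50: 5.2, 95.5; 4.00: 6.3, 90.8; 6.00: 10.5, 88.6; 10.0: 17.8, 84.2; 20.0: 31.4, 68.2; 30.0: 44.4, 54.4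
- winter (time / min: target / %, starting material / %): 2.50: 3.9, 98.7; 4.00: 3.6, 95.5; 6.00: 6.8, 93.2; 10.0: 11.4, 89.7; 20.0: 21.4, 79.1; 30.0: 29.4, 69.8
- dusk (time / min: target / %, starting material / %): 2.50: 3.2, 96.8; 5.00: 5.0, 96.7; 8.00: 6.1, 93.6; 15.0: 12.3, 86.6; 30.0: 27.1, 72.4

(standard deviation of a reading: 1 percentage point)

* the flasks by amount of target, in percent of the starting material charged, highest first, at 30 min (zeta / gamma / beta / delta / eta / alpha)
* the amount of target, in percent of the starting material charged of the flask you put first, at 30 min
* the amount of target, in percent of the starting material charged of the flask you put last, at 30 min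



- Slowness is what you take over: in the noon run 54.4% of the starting material still stood at 30.0 min. You can therefore reckon these flasks by counting catalyst turns.
- Let T be target made per minute per catalyst charged, and S the mean starting-material level over a run. Noon gives 4.07 /min at 3.42 mM, and winter gives 11.0 /min at 15.4 mM.
- So from noon to winter S grows by a factor of 4.50 and T by a factor of 2.70. I write T = Tmax·S/(K+S), and these two readings give Tmax = 21.6 /min and K = 14.8 mM.
- Dusk, unused so far and with less catalyst, then comes out at 25.5% against a reading of 27.1%.
- Noon, winter and dusk share one reagent charge, 0.0176 M, so they cannot test reagent. Leaving it out of T is my assumption.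
- Gamma, first pass at its charge: 8.16% target. Put that back in and the mean level is 24.0 mM, where gamma's turnover rate, target made per minute per catalyst charged, is 13.4 /min. Going round once more gives 8.03% at 30 min.
- Zeta on a first pass gives 14.5%, so I put gamma last.
- Do not top up gamma with starting material: the percent is T times catalyst times time over the charge, and the charge grows while T levels off.
- The forecast says eta > beta > delta > alpha > gamma > zeta, top 99%, low 16%, with gamma at 25, on the ground “I assume first order in reagent”. My gamma is lower than that.

Result: eta > delta > alpha > beta > zeta > gamma, top 86.5%, low 8.14%.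

    reagent + free catalyst → catalyst intermediate A (k = 720 /M/s)
    catalyst intermediate A ⇌ catalyst intermediate B (K = 0.980, k = 0.670 /s)
    starting material + catalyst intermediate B → catalyst intermediate C (k = 52.0 /M/s)
    catalyst intermediate C → released group + catalyst intermediate D (k = 0.805 /s)
    catalyst intermediate D → free catalyst + target (k = 27.4 /s)

- Gamma's 8.14% means a turnover rate of 13.6 /min, against 13.4 /min carried. Changing only the reagent from noon to gamma's charge leaves target at 45.0% against 44.9%, while changing only the catalyst gives 16.4%. The time allowed is the main reason for gamma's shortfall: gamma stands at 8.14% at 30 min and reaches 67.0% at ten times that time.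
- Gamma's neighbour, with 1.20 µM of free catalyst: the carried 13.4 /min gives 1.93%, and the computed flask gives 1.98%.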